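**Retrosynthetic overview**
1. Target 22 ← penta-tert-butyl ester 20 by acidolysis. The only ring, the anhydride, closes last, by itself, from the freed dialkylmaleic acid.
2. 20 ← (Z)-selective Still–Gennari olefination of α-chiral aldehyde 11 with β-chiral phosphonate 18 (forms the trisubstituted alkene, joins the halves).
3. 11 ← key C–C bond CH2–CH(Et): enantioselective photoredox/enamine coupling of the maleate-derived allylic radical with butanal.
4. Radical precursor 8 ← acetylenedicarboxylate + 1-butyne + formaldehyde (syn-carbocupration, trapping, bromination).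
5. 18 ← Pd-catalysed asymmetric allylic alkylation of a cyclopentenyl acetate with a phosphonoacetate, then oxidative ring cleavage (cyclopentene = latent glutarate).

Assumption: the facial preferences of the imidazolidinone (step 4) and the Trost ligand (step 7) follow the published models; if a first run shows the opposite sense, the antipodal catalyst is used and nothing else changes.

**Step 1**
Reactants: 1 acetylenedicarboxylic acid
Product: 2 di-tert-butyl but-2-ynedioate
Conditions: isobutylene (excess), H2SO4 (cat.), CH2Cl2, sealed vessel, rt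
Reagents that add atoms: isobutylene CC(C)=C
Why: Acid-catalysed addition of the carboxylic acids to isobutylene gives tert-butyl esters that survive organocopper and enamine chemistry and fall without base at the end.

**Step 2**
Reactants: 2 di-tert-butyl but-2-ynedioate; 3 1-butyne
Product: 7 di-tert-butyl 2-[(E)-but-1-enyl]-3-(hydroxymethyl)maleate, via butenylzirconocene chloride 4 (not isolated), via butenylcopper 5 (not isolated), via vinylcopper adduct 6 (not isolated)
Conditions: 3, Cp2Zr(H)Cl, THF, rt; CuCl·2LiCl, 0 °C; 2, −78 °C; monomeric CH2O in THF, −78 → −40 °C; aq. NH4Cl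
Reagents that add atoms: formaldehyde C=O
Why: Hydrozirconation gives the (E)-alkenyl metal, transmetallation to copper and syn-carbocupration of the ynedioate place butenyl and copper cis (so the esters are cis), and the α-cuprio ester is trapped with retention by formaldehyde (tandem conjugate addition–aldol); the CH2OH is trans to the distal ester and cannot lactonise.

**Step 3**
Reactants: 7 di-tert-butyl 2-[(E)-but-1-enyl]-3-(hydroxymethyl)maleate
Product: 8 di-tert-butyl 2-(bromomethyl)-3-[(E)-but-1-enyl]maleate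
Conditions: CBr4, PPh3, CH2Cl2, 0 °C
Reagents that add atoms: carbon tetrabromide BrC(Br)(Br)Br
Why: The Appel reaction converts the primary allylic alcohol into the bromide under neutral conditions, leaving esters and alkene geometry untouched.

**Step 4**
Reactants: 8 di-tert-butyl 2-(bromomethyl)-3-[(E)-but-1-enyl]maleate; 9 butanal (3 equiv)
Product: 11 di-tert-butyl 2-[(E)-but-1-enyl]-3-[(2R)-2-formylbutyl]maleate, via allyl radical 10 (not isolated)
Conditions: (2R,5S)-2-tert-butyl-3,5-dimethylimidazolidin-4-one·CF3SO3H (20 mol %), fac-Ir(ppy)3 [tris(2-phenylpyridinato)iridium] (0.5 mol %), 2,6-lutidine, DMF, blue LEDs, 10 °C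
Reagents that add atoms: none
Why: Proposed new method: the excited iridium complex reduces the electron-poor allylic bromide to the vinylogous α-acyl radical 10, which is electrophilic and should add through its unhindered CH2 terminus (the only mode that keeps the diene diester conjugated) to the Si face of the (E)-enamine of butanal, whose Re face is blocked by the C5 methyl of the trans-imidazolidinone, giving the (R)-aldehyde after oxidation of the α-amino radical and hydrolysis; the closest known reaction is the photoredox organocatalytic enantioselective α-alkylation and α-benzylation of aldehydes with bromomalonates and electron-poor benzyl bromides.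

**Step 5**
Reactants: 12 tert-butyl acetate
Product: 13 tert-butyl 2-[bis(2,2,2-trifluoroethoxy)phosphoryl]acetate
Conditions: LiN(SiMe3)2 (2.2 equiv), THF, −78 °C; ClP(O)(OCH2CF3)2, −78 → 0 °C
Reagents that add atoms: bis(2,2,2-trifluoroethyl) phosphorochloridate O=P(Cl)(OCC(F)(F)F)OCC(F)(F)F
Why: C-phosphorylation of the ester enolate (second equivalent of base because the product is more acidic) is the standard entry to Still–Gennari reagents.

**Step 6**
Reactants: 14 cyclopent-2-en-1-ol (racemic)
Product: 15 cyclopent-2-en-1-yl acetate (racemic)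
Conditions: Ac2O, pyridine, DMAP (cat.), CH2Cl2, 0 °C → rt
Reagents that add atoms: acetic anhydride CC(=O)OC(C)=O
Why: Routine acetylation gives the ionisable allylic ester needed for palladium allyl chemistry.

**Step 7**
Reactants: 13 tert-butyl 2-[bis(2,2,2-trifluoroethoxy)phosphoryl]acetate; 15 cyclopent-2-en-1-yl acetate
Product: 16 tert-butyl 2-[bis(2,2,2-trifluoroethoxy)phosphoryl]-2-[(1S)-cyclopent-2-en-1-yl]acetate (both epimers at C2)
Conditions: [Pd(C3H5)Cl]2 (2.5 mol %), (R,R)-DACH-phenyl Trost ligand (7.5 mol %), NaH, (n-C6H13)4NBr, CH2Cl2, 0 °C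
Reagents that add atoms: none
Why: Trost asymmetric allylic alkylation: both enantiomers of 15 ionise to the same symmetrical cyclopentenyl palladium complex and the ligand pocket steers the soft phosphonoacetate anion to one terminus, setting the (S) ring carbon as in the malonate benchmark; the phosphorus-bearing carbon is uncontrolled but becomes the carbanion in step 10.

**Step 8**
Reactants: 16 tert-butyl 2-[bis(2,2,2-trifluoroethoxy)phosphoryl]-2-[(1S)-cyclopent-2-en-1-yl]acetate
Product: 17 (2S)-2-{2-tert-butoxy-2-oxo-1-[bis(2,2,2-trifluoroethoxy)phosphoryl]ethyl}pentanedioic acid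
Conditions: RuCl3·xH2O (2 mol %), NaIO4 (4.5 equiv), EtOAc/MeCN/H2O, rt
Reagents that add atoms: sodium periodate [Na+].[O-]I(=O)(=O)=O; water O
Why: RuO4-catalysed oxidative cleavage (Sharpless conditions) of the ring alkene unmasks the glutaric acid, the vinylic carbon next to the stereocentre becoming its carboxyl group without touching the stereocentre.

**Step 9**
Reactants: 17 (2S)-2-{2-tert-butoxy-2-oxo-1-[bis(2,2,2-trifluoroethoxy)phosphoryl]ethyl}pentanedioic acid
Product: 18 tri-tert-butyl (2S)-1-[bis(2,2,2-trifluoroethoxy)phosphoryl]butane-1,2,4-tricarboxylate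
Conditions: tert-butyl 2,2,2-trichloroacetimidate (4 equiv), BF3·OEt2 (cat.), CH2Cl2/cyclohexane, rt
Reagents that add atoms: tert-butyl 2,2,2-trichloroacetimidate CC(C)(C)OC(=N)C(Cl)(Cl)Cl
Why: Acid-catalysed imidate esterification protects both acids without base, so all five carboxyl groups fall in one acidolysis and the hindered esters resist Dieckmann closure onto the phosphonate anion.

**Step 10**
Reactants: 18 tri-tert-butyl (2S)-1-[bis(2,2,2-trifluoroethoxy)phosphoryl]butane-1,2,4-tricarboxylate; 11 di-tert-butyl 2-[(E)-but-1-enyl]-3-[(2R)-2-formylbutyl]maleate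
Product: 20 penta-tert-butyl (3R,4Z,6R,8Z,10E)-6-ethyltrideca-4,8,10-triene-1,3,4,8,9-pentacarboxylate, via potassium phosphonate anion 19 (not isolated)
Conditions: KN(SiMe3)2 (1.0 equiv), 18-crown-6 (3 equiv), THF, −78 °C; then 11, −78 → −40 °C
Reagents that add atoms: none
Why: Still–Gennari variant of the Horner–Wadsworth–Emmons reaction: the dissociated potassium anion adds irreversibly and the adduct collapses fast, giving the kinetic enoate with the aldehyde chain cis to the ester, i.e. the (Z)-alkene; the preformed stabilised anion is too weak a base to epimerise either stereocentre (C3 is R only because the priority order changes once phosphorus is lost).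

**Step 11**
Reactants: 20 penta-tert-butyl (3R,4Z,6R,8Z,10E)-6-ethyltrideca-4,8,10-triene-1,3,4,8,9-pentacarboxylate
Product: 22 (2R)-2-{(1Z,3R)-3-[(4-[(E)-but-1-enyl]-2,5-dioxo-2,5-dihydrofuran-3-yl)methyl]-1-carboxypent-1-en-1-yl}pentanedioic acid, via pentacarboxylic acid 21 (not isolated)
Conditions: CF3CO2H/CH2Cl2 (1:2), 0 °C → rt; evaporate; H2O/MeCN, lyophilise
Reagents that add atoms: none
Why: Acidolysis of the tert-butyl esters (loss of isobutylene) uses no base, so the glutarate centre and the (Z)-alkene cannot equilibrate, and the dialkylmaleic acid of 21 dehydrates spontaneously to the anhydride while the alkylidenesuccinic acid stays open.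

**Compound list**
1 | acetylenedicarboxylic acid | OC(=O)C#CC(=O)O | starting material
2 | di-tert-butyl but-2-ynedioate | CC(C)(C)OC(=O)C#CC(=O)OC(C)(C)C | intermediate
3 | 1-butyne | CCC#C | starting material
4 | (E)-but-1-enylzirconocene chloride (not isolated) | CC/C=C/[Zr](Cl)(C1C=CC=C1)C1C=CC=C1 | intermediate
5 | (E)-but-1-enylcopper (not isolated) | CC/C=C/[Cu] | intermediate
6 | di-tert-butyl 2-[(E)-but-1-enyl]-3-cupriomaleate (not isolated) | CC/C=C/C(/C(=O)OC(C)(C)C)=C(\[Cu])C(=O)OC(C)(C)C | intermediate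
7 | di-tert-butyl 2-[(E)-but-1-enyl]-3-(hydroxymethyl)maleate | CC/C=C/C(/C(=O)OC(C)(C)C)=C(\CO)C(=O)OC(C)(C)C | intermediate
8 | di-tert-butyl 2-(bromomethyl)-3-[(E)-but-1-enyl]maleate | CC/C=C/C(/C(=O)OC(C)(C)C)=C(\CBr)C(=O)OC(C)(C)C | intermediate
9 | butanal | CCCC=O | starting material
10 | allyl radical from 8 (not isolated) | CC/C=C/C(/C(=O)OC(C)(C)C)=C(\[CH2])C(=O)OC(C)(C)C | intermediate
11 | di-tert-butyl 2-[(E)-but-1-enyl]-3-[(2R)-2-formylbutyl]maleate | CC/C=C/C(/C(=O)OC(C)(C)C)=C(\C[C@H](C=O)CC)C(=O)OC(C)(C)C | intermediate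
12 | tert-butyl acetate | CC(=O)OC(C)(C)C | starting material
13 | tert-butyl 2-[bis(2,2,2-trifluoroethoxy)phosphoryl]acetate | CC(C)(C)OC(=O)CP(=O)(OCC(F)(F)F)OCC(F)(F)F | intermediate
14 | cyclopent-2-en-1-ol (racemic) | OC1C=CCC1 | starting material
15 | cyclopent-2-en-1-yl acetate (racemic) | CC(=O)OC1C=CCC1 | intermediate
16 | tert-butyl 2-[bis(2,2,2-trifluoroethoxy)phosphoryl]-2-[(1S)-cyclopent-2-en-1-yl]acetate | CC(C)(C)OC(=O)C([C@@H]1C=CCC1)P(=O)(OCC(F)(F)F)OCC(F)(F)F | intermediate
17 | (2S)-2-{2-tert-butoxy-2-oxo-1-[bis(2,2,2-trifluoroethoxy)phosphoryl]ethyl}pentanedioic acid | CC(C)(C)OC(=O)C([C@@H](CCC(=O)O)C(=O)O)P(=O)(OCC(F)(F)F)OCC(F)(F)F | intermediate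
18 | tri-tert-butyl (2S)-1-[bis(2,2,2-trifluoroethoxy)phosphoryl]butane-1,2,4-tricarboxylate | CC(C)(C)OC(=O)C([C@@H](CCC(=O)OC(C)(C)C)C(=O)OC(C)(C)C)P(=O)(OCC(F)(F)F)OCC(F)(F)F | intermediate
19 | potassium salt of the phosphonate carbanion of 18 (not isolated) | [K+].CC(C)(C)OC(=O)[C-]([C@@H](CCC(=O)OC(C)(C)C)C(=O)OC(C)(C)C)P(=O)(OCC(F)(F)F)OCC(F)(F)F | intermediate
20 | penta-tert-butyl (3R,4Z,6R,8Z,10E)-6-ethyltrideca-4,8,10-triene-1,3,4,8,9-pentacarboxylate | CC/C=C/C(/C(=O)OC(C)(C)C)=C(\C[C@H](/C=C(\C(=O)OC(C)(C)C)[C@@H](CCC(=O)OC(C)(C)C)C(=O)OC(C)(C)C)CC)C(=O)OC(C)(C)C | intermediate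
21 | (3R,4Z,6R,8Z,10E)-6-ethyltrideca-4,8,10-triene-1,3,4,8,9-pentacarboxylic acid (not isolated) | CC/C=C/C(/C(=O)O)=C(\C[C@H](/C=C(\C(=O)O)[C@@H](CCC(=O)O)C(=O)O)CC)C(=O)O | intermediate
22 | (2R)-2-{(1Z,3R)-3-[(4-[(E)-but-1-enyl]-2,5-dioxo-2,5-dihydrofuran-3-yl)methyl]-1-carboxypent-1-en-1-yl}pentanedioic acid | CC/C=C/C1=C(C[C@H](/C=C(\C(=O)O)[C@@H](CCC(=O)O)C(=O)O)CC)C(=O)OC1=O | target

**Totals**
Total step count: 11. Longest linear sequence: 6 (steps 1, 2, 3, 4, 10, 11; the branch 5, 7, 8, 9, 10, 11 is equally long).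

**Steps most likely to fail**

Step 4. The delocalised radical 10 may add too slowly to the enamine, couple through its far terminus, or lose the cis-diester or (E)-butenyl geometry (bond rotation in the radical, or energy transfer from the photocatalyst). The fallback sets out from 8 and comes back at 11, and makes the bond by auxiliary-controlled enolate alkylation instead. (S)-4-Benzyl-3-butanoyloxazolidin-2-one F1 (from butanoyl chloride and lithiated (S)-4-benzyloxazolidin-2-one) is deprotonated with NaN(SiMe3)2 in THF at −78 °C and alkylated with 8 on the face away from the benzyl group, giving di-tert-butyl 2-[(E)-but-1-enyl]-3-{(2R)-2-[(4S)-4-benzyl-2-oxooxazolidine-3-carbonyl]butyl}maleate F2. LiBH4 in wet Et2O at 0 °C gives di-tert-butyl 2-[(E)-but-1-enyl]-3-[(2R)-2-(hydroxymethyl)butyl]maleate F3, and Dess–Martin oxidation gives 11.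

Step 10. Both partners are branched next to the reacting carbons, so addition may be slow and the Z:E ratio may erode on warming; the dienyl maleate is also a possible conjugate acceptor. The fallback sets out from 13 and 11 and comes back at 21; it olefinates with an unbranched reagent and sets the glutarate centre afterwards.
- (R)-4-Benzyl-3-(bromoacetyl)oxazolidin-2-one F4 (from bromoacetyl bromide and the lithiated auxiliary) alkylates the sodium salt of 13 to give tert-butyl 4-[(4R)-4-benzyl-2-oxooxazolidin-3-yl]-4-oxo-2-[bis(2,2,2-trifluoroethoxy)phosphoryl]butanoate F5.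
- The conditions of step 10 with 11 give di-tert-butyl 2-[(E)-but-1-enyl]-3-{(2R,3Z)-6-[(4R)-4-benzyl-2-oxooxazolidin-3-yl]-4-(tert-butoxycarbonyl)-2-ethyl-6-oxohex-3-enyl}maleate F6.
- The titanium enolate of the imide (TiCl3(OiPr), i-Pr2NEt, CH2Cl2, −78 → 0 °C) adds to tert-butyl acrylate under auxiliary control to give the (5R) Michael adduct of F6 F7.
- LiOH/H2O2 at 0 °C gives the 1,4,8,9-tetra-tert-butyl ester of 21 F8, and the acidolysis of step 11 takes it through 21 to 22.

Step 2. Vinylcopper 6 may react sluggishly with formaldehyde or isomerise on warming, after which the hydroxymethyl compound lactonises. The fallback sets out from 2 and comes back at 7, and brings in the one-carbon unit by cross-coupling. The same carbocupration is quenched with I2 at −78 °C to give di-tert-butyl 2-[(E)-but-1-enyl]-3-iodomaleate F9, and Stille coupling with (tributylstannyl)methanol (Pd(PPh3)4, dioxane, 80 °C) gives 7.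

**Further compounds**
F1 | step 4 | (S)-4-benzyl-3-butanoyloxazolidin-2-one | CCCC(=O)N1[C@@H](Cc2ccccc2)COC1=O
F2 | step 4 | di-tert-butyl 2-[(E)-but-1-enyl]-3-{(2R)-2-[(4S)-4-benzyl-2-oxooxazolidine-3-carbonyl]butyl}maleate | CC/C=C/C(/C(=O)OC(C)(C)C)=C(\C[C@@H](CC)C(=O)N1[C@@H](Cc2ccccc2)COC1=O)C(=O)OC(C)(C)C
F3 | step 4 | di-tert-butyl 2-[(E)-but-1-enyl]-3-[(2R)-2-(hydroxymethyl)butyl]maleate | CC/C=C/C(/C(=O)OC(C)(C)C)=C(\C[C@H](CO)CC)C(=O)OC(C)(C)C
F4 | step 10 | (R)-4-benzyl-3-(bromoacetyl)oxazolidin-2-one | BrCC(=O)N1[C@H](Cc2ccccc2)COC1=O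
F5 | step 10 | tert-butyl 4-[(4R)-4-benzyl-2-oxooxazolidin-3-yl]-4-oxo-2-[bis(2,2,2-trifluoroethoxy)phosphoryl]butanoate | CC(C)(C)OC(=O)C(CC(=O)N1[C@H](Cc2ccccc2)COC1=O)P(=O)(OCC(F)(F)F)OCC(F)(F)F
F6 | step 10 | di-tert-butyl 2-[(E)-but-1-enyl]-3-{(2R,3Z)-6-[(4R)-4-benzyl-2-oxooxazolidin-3-yl]-4-(tert-butoxycarbonyl)-2-ethyl-6-oxohex-3-enyl}maleate | CC/C=C/C(/C(=O)OC(C)(C)C)=C(\C[C@H](/C=C(\C(=O)OC(C)(C)C)CC(=O)N1[C@H](Cc2ccccc2)COC1=O)CC)C(=O)OC(C)(C)C
F7 | step 10 | Michael adduct of F6 with tert-butyl acrylate, (5R) at the new glutarate carbon | CC/C=C/C(/C(=O)OC(C)(C)C)=C(\C[C@H](/C=C(\C(=O)OC(C)(C)C)[C@@H](CCC(=O)OC(C)(C)C)C(=O)N1[C@H](Cc2ccccc2)COC1=O)CC)C(=O)OC(C)(C)C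
F8 | step 10 | (3R,4Z,6R,8Z,10E)-1,4,8,9-tetrakis(tert-butoxycarbonyl)-6-ethyltrideca-4,8,10-triene-3-carboxylic acid | CC/C=C/C(/C(=O)OC(C)(C)C)=C(\C[C@H](/C=C(\C(=O)OC(C)(C)C)[C@@H](CCC(=O)OC(C)(C)C)C(=O)O)CC)C(=O)OC(C)(C)C
F9 | step 2 | di-tert-butyl 2-[(E)-but-1-enyl]-3-iodomaleate | CC/C=C/C(/C(=O)OC(C)(C)C)=C(\I)C(=O)OC(C)(C)C
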